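The plan rests on making the C8–C9 bond of ring B (the cyclohexene ring; drimane numbering, C11 = benzylic CH2) last. C9 is the one carbon that touches both the alkene carbon C8 and the arylmethyl carbon C11, so a C9=C11 vinyl group on the quaternary carbon C10 can take an alkenylnickel at C8 and pass C11 on to an aryl iodide. One nickel-catalysed reductive alkenyl-arylation thus forms C8–C9 and C11–aryl, closes ring B as a trans-fused decalin, joins the terpenoid and aromatic halves and sets C9. Its precursor is a monocyclic cyclohexanone carrying the vinyl group and a (Z)-3-iodobut-2-enyl chain on adjacent carbons.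

Key step: step 7

Remark: atoms are numbered as in a drimane (C1–C4 and C5/C10 in ring A, C5–C10 in ring B, C11 the benzylic CH2); in step 3 the enantiomer of the carbene ligand that delivers the (S)-configured quaternary carbon is assumed.

Step 1
Reactants: 1 but-2-yn-1-ol
Product: 3 (2Z)-3-iodobut-2-en-1-ol, via sodium alkenylalanate 2 (not isolated)
Conditions: NaAlH2(OCH2CH2OMe)2, THF, 0 °C to rt; then I2, THF, −78 to 0 °C
Reagents that add atoms: iodine, [I][I]
Why: Hydroxyl-directed trans-hydroalumination of the propargylic alcohol puts aluminium on C3 inside a five-membered alanate, and iodinolysis of the C–Al bond with retention should give the Z alkenyl iodide (hydroalumination–iodination), with iodine and the CH2O group cis as ring B later requires.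

Step 2
Reactants: 3 (2Z)-3-iodobut-2-en-1-ol
Product: 4 (2Z)-1-bromo-3-iodobut-2-ene
Conditions: PBr3, pyridine (cat.), Et2O, 0 °C
Reagents that add atoms: phosphorus tribromide, BrP(Br)Br
Why: Bromination of the primary allylic alcohol with PBr3 (SN2 at carbon via the phosphite ester) should leave the alkenyl iodide and its Z geometry untouched.

Step 3
Reactants: 5 3-methylcyclohex-2-en-1-one
Product: 7 trimethyl({(3S)-3-methyl-3-[1-(trimethylsilyl)ethenyl]cyclohex-1-en-1-yl}oxy)silane, via aluminium enolate 6 (not isolated)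
Conditions: HC≡CSiMe3, iBu2AlH, hexanes/THF, 55 °C; then 5, Cu(OTf)2 (5 mol %), chiral sulfonate-bearing N-heterocyclic carbene (added as the silver carbene complex made from its imidazolinium salt and Ag2O, 2.5 mol %), THF, −78 to 4 °C; then Me3SiOTf, −78 to 0 °C
Reagents that add atoms: ethynyltrimethylsilane, C#C[Si](C)(C)C; trimethylsilyl trifluoromethanesulfonate, C[Si](C)(C)OS(=O)(=O)C(F)(F)F
Why: Copper-catalysed enantioselective conjugate addition of an alkenylaluminium to a β-methyl cyclic enone is a known route to a vinyl-type quaternary carbon: the chiral carbene–copper complex selects the enone face and so sets C10 (S), and O-silylation of the aluminium enolate stores the enolate regiochemistry toward C5.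

Step 4
Reactants: 7 trimethyl({(3S)-3-methyl-3-[1-(trimethylsilyl)ethenyl]cyclohex-1-en-1-yl}oxy)silane; 4 (2Z)-1-bromo-3-iodobut-2-ene
Product: 9 (2R,3S)-2-[(2Z)-3-iodobut-2-en-1-yl]-3-methyl-3-[1-(trimethylsilyl)ethenyl]cyclohexan-1-one, via lithium enolate 8 (not isolated)
Conditions: MeLi, THF, 0 °C to rt; then HMPA, 4, −78 to −20 °C
Reagents that add atoms: none
Why: MeLi cleaves the O–Si bond to the regiodefined lithium enolate, and its C-alkylation by the reactive allylic bromide (enolate alkylation) should occur anti to the bulky 1-silylvinyl group on the neighbouring quaternary carbon, which sets C5 (R) with the side chain trans to that group and cis to the methyl, as a trans ring fusion needs.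

Step 5
Reactants: 9 (2R,3S)-2-[(2Z)-3-iodobut-2-en-1-yl]-3-methyl-3-[1-(trimethylsilyl)ethenyl]cyclohexan-1-one
Product: 10 (2R,3R)-3-ethenyl-2-[(2Z)-3-iodobut-2-en-1-yl]-3-methylcyclohexan-1-one
Conditions: CF3CO2H, CH2Cl2, 0 °C
Reagents that add atoms: none
Why: ipso-Protonation of the vinylsilane gives a β-silyl cation that loses silicon (protodesilylation) to unveil the C9=C11 vinyl group; short contact at 0 °C is chosen so that the ketone does not enolise toward C5.

Step 6
Reactants: 11 2-(2,5-dimethoxyphenyl)ethan-1-ol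
Product: 12 2-(4-iodo-2,5-dimethoxyphenyl)ethan-1-ol
Conditions: N-iodosuccinimide, CF3CO2H (cat.), MeCN, rt
Reagents that add atoms: N-iodosuccinimide, O=C1CCC(=O)N1I
Why: Electrophilic aromatic iodination should go to the position para to the alkyl chain and ortho to a methoxy group, the most activated unhindered site of a 2-alkyl-1,4-dimethoxybenzene.

Step 7
Reactants: 10 (2R,3R)-3-ethenyl-2-[(2Z)-3-iodobut-2-en-1-yl]-3-methylcyclohexan-1-one; 12 2-(4-iodo-2,5-dimethoxyphenyl)ethan-1-ol
Product: 13 (4aR,5R,8aR)-5-{[4-(2-hydroxyethyl)-2,5-dimethoxyphenyl]methyl}-4a,6-dimethyl-3,4,4a,5,8,8a-hexahydronaphthalen-1(2H)-one (trans-fused, arylmethyl group α on C9)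
Conditions: NiBr2(MeOCH2CH2OMe) (15 mol %), 4,4′-di-tert-butyl-2,2′-bipyridine (20 mol %), Mn powder (3 equiv), NaI (0.5 equiv), DMA, 30 °C, 12 (1.5 equiv) added slowly
Reagents that add atoms: none
Why: Proposed new method: zerovalent nickel (from NiBr2 and Mn) should add oxidatively to the alkenyl C8–I bond of 10, which is more reactive than the electron-rich, ortho-substituted aryl iodide; the alkenylnickel then inserts the C9=C11 vinyl group by syn-carbometalation, forming C8–C9, and the primary C11–nickel species, after single-electron reduction by Mn, adds 12 oxidatively and eliminates reductively to forge C11–aryl. The closest known reaction type is the nickel-catalysed reductive dicarbofunctionalisation of tethered alkenes (cyclisation of an aryl halide onto an alkene followed by cross-electrophile coupling with a second sp2 halide); new here are the alkenyl iodide initiator, the six-membered ring and a monosubstituted alkene whose alkylnickel carries a β-hydrogen. Ring B closes in the 6-exo-trig mode (not 7-endo) through a chair-like, trans-fused transition state that is fixed by the trans arrangement of the vinyl group on C10 and the iodobutenyl chain on C5. The new stereocentre C9 is controlled by the substrate: the eclipsed four-centre insertion geometry holds the C9–C11 bond perpendicular to the plane of the C7=C8 unit, which in the chair-like array is the pseudoaxial α position, anti to the axial C10 methyl and free of A(1,2) strain with the C8 methyl, so that C9–H should end up β as required. The step needs cyclisation to outrun direct alkenyl–aryl coupling and the alkylnickel to couple faster than it loses the C9 hydrogen; intramolecularity, slow addition of 12 and nitrogen ligands on nickel, under which alkylnickel species with β-hydrogens couple routinely, are relied on for this.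

Step 8
Reactants: 13 (4aR,5R,8aR)-5-{[4-(2-hydroxyethyl)-2,5-dimethoxyphenyl]methyl}-4a,6-dimethyl-3,4,4a,5,8,8a-hexahydronaphthalen-1(2H)-one
Product: 15 (2R,4aR,5R,8aR)-5-{[4-(2-hydroxyethyl)-2,5-dimethoxyphenyl]methyl}-2,4a,6-trimethyl-3,4,4a,5,8,8a-hexahydronaphthalen-1(2H)-one, via dilithium enolate alkoxide 14 (not isolated)
Conditions: LiN(iPr)2 (2.2 equiv), THF, −78 °C; then MeI (1.1 equiv), −78 to −40 °C
Reagents that add atoms: iodomethane, CI
Why: After the alkoxide has formed, LiN(iPr)2 removes the less hindered C3 proton (kinetic enolate) and MeI should enter axially from the α face of the rigid trans-decalone enolate, the β face being blocked in the boat-like alternative by the axial C10 methyl, which sets C3 (R) with the methyl axial and trans to the C10 methyl (enolate alkylation); the lithium alkoxide is not methylated at this temperature.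

Step 9
Reactants: 15 (2R,4aR,5R,8aR)-5-{[4-(2-hydroxyethyl)-2,5-dimethoxyphenyl]methyl}-2,4a,6-trimethyl-3,4,4a,5,8,8a-hexahydronaphthalen-1(2H)-one
Product: 16 2-(2,5-dimethoxy-4-{[(1R,4aS,6R,8aR)-2,6,8a-trimethyl-5-methylidene-1,4,4a,5,6,7,8,8a-octahydronaphthalen-1-yl]methyl}phenyl)ethan-1-ol
Conditions: Zn, CH2Br2, TiCl4, THF/CH2Cl2, 0 °C to rt
Reagents that add atoms: dibromomethane, BrCBr
Why: Takai–Lombardo methylenation uses a non-basic zinc–titanium gem-dimetallic that should convert the hindered, enolisable ketone into the exocyclic methylene without epimerising the axial C3 methyl; the free hydroxyl only consumes reagent.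

Step 10
Reactants: 16 2-(2,5-dimethoxy-4-{[(1R,4aS,6R,8aR)-2,6,8a-trimethyl-5-methylidene-1,4,4a,5,6,7,8,8a-octahydronaphthalen-1-yl]methyl}phenyl)ethan-1-ol
Product: 18 2-(2,5-dimethoxy-4-{[(1R,4aS,6R,8aR)-2,6,8a-trimethyl-5-methylidene-1,4,4a,5,6,7,8,8a-octahydronaphthalen-1-yl]methyl}phenyl)acetic acid, via arylacetaldehyde 17 (not isolated)
Conditions: TEMPO (cat.), PhI(OAc)2, MeCN/H2O, rt
Reagents that add atoms: water, O
Why: Oxoammonium oxidation (TEMPO/PhI(OAc)2) in aqueous MeCN takes the primary alcohol through the aldehyde hydrate to the acid and should leave both alkenes and the dimethoxyarene alone.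

Step 11
Reactants: 18 2-(2,5-dimethoxy-4-{[(1R,4aS,6R,8aR)-2,6,8a-trimethyl-5-methylidene-1,4,4a,5,6,7,8,8a-octahydronaphthalen-1-yl]methyl}phenyl)acetic acid
Product: 20 2-(2,5-dihydroxy-4-{[(1R,4aS,6R,8aR)-2,6,8a-trimethyl-5-methylidene-1,4,4a,5,6,7,8,8a-octahydronaphthalen-1-yl]methyl}phenyl)acetic acid (CNP0137474.1), via quinone acid 19 (not isolated)
Conditions: (NH4)2Ce(NO3)6, MeCN/H2O, 0 °C; then Na2S2O4, H2O/EtOAc, rt
Reagents that add atoms: water, O
Why: Oxidative demethylation of the 1,4-dimethoxyarene by (NH4)2Ce(NO3)6 (water attacks the arene radical cation at the methoxy-bearing carbons) should give the quinone, which dithionite reduces in the same work-up to the hydroquinone; no stereocentre is involved.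

Compound list
1 | but-2-yn-1-ol | CC#CCO | starting material
2 | sodium alkenylalanate (sodium 2,2-bis(2-methoxyethoxy)-3-methyl-2,5-dihydro-1,2-oxaaluminol-2-uide) | CC1=CCO[Al-]1(OCCOC)OCCOC.[Na+] | intermediate
3 | (2Z)-3-iodobut-2-en-1-ol | C/C(I)=C/CO | intermediate
4 | (2Z)-1-bromo-3-iodobut-2-ene | C/C(I)=C/CBr | intermediate
5 | 3-methylcyclohex-2-en-1-one | CC1=CC(=O)CCC1 | starting material
6 | diisobutylaluminium (3S)-3-methyl-3-[1-(trimethylsilyl)ethenyl]cyclohex-1-en-1-olate | CC(C)C[Al](CC(C)C)OC1=C[C@@](C)(C(=C)[Si](C)(C)C)CCC1 | intermediate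
7 | trimethyl({(3S)-3-methyl-3-[1-(trimethylsilyl)ethenyl]cyclohex-1-en-1-yl}oxy)silane | C[Si](C)(C)OC1=C[C@@](C)(C(=C)[Si](C)(C)C)CCC1 | intermediate
8 | lithium (3S)-3-methyl-3-[1-(trimethylsilyl)ethenyl]cyclohex-1-en-1-olate | [Li]OC1=C[C@@](C)(C(=C)[Si](C)(C)C)CCC1 | intermediate
9 | (2R,3S)-2-[(2Z)-3-iodobut-2-en-1-yl]-3-methyl-3-[1-(trimethylsilyl)ethenyl]cyclohexan-1-one | O=C1CCC[C@](C)(C(=C)[Si](C)(C)C)[C@H]1C/C=C(/C)I | intermediate
10 | (2R,3R)-3-ethenyl-2-[(2Z)-3-iodobut-2-en-1-yl]-3-methylcyclohexan-1-one | O=C1CCC[C@](C)(C=C)[C@H]1C/C=C(/C)I | intermediate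
11 | 2-(2,5-dimethoxyphenyl)ethan-1-ol | COc1ccc(OC)c(CCO)c1 | starting material
12 | 2-(4-iodo-2,5-dimethoxyphenyl)ethan-1-ol | COc1cc(I)c(OC)cc1CCO | intermediate
13 | (4aR,5R,8aR)-5-{[4-(2-hydroxyethyl)-2,5-dimethoxyphenyl]methyl}-4a,6-dimethyl-3,4,4a,5,8,8a-hexahydronaphthalen-1(2H)-one | O=C1CCC[C@]2(C)[C@H](Cc3cc(OC)c(CCO)cc3OC)C(C)=CC[C@@H]12 | intermediate
14 | dilithium salt of 13 (C3–C4 enolate and side-chain alkoxide) | [Li]OC1=CCC[C@]2(C)[C@H](Cc3cc(OC)c(CCO[Li])cc3OC)C(C)=CC[C@@H]12 | intermediate
15 | (2R,4aR,5R,8aR)-5-{[4-(2-hydroxyethyl)-2,5-dimethoxyphenyl]methyl}-2,4a,6-trimethyl-3,4,4a,5,8,8a-hexahydronaphthalen-1(2H)-one | O=C1[C@H](C)CC[C@]2(C)[C@H](Cc3cc(OC)c(CCO)cc3OC)C(C)=CC[C@@H]12 | intermediate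
16 | 2-(2,5-dimethoxy-4-{[(1R,4aS,6R,8aR)-2,6,8a-trimethyl-5-methylidene-1,4,4a,5,6,7,8,8a-octahydronaphthalen-1-yl]methyl}phenyl)ethan-1-ol | C=C1[C@H](C)CC[C@]2(C)[C@H](Cc3cc(OC)c(CCO)cc3OC)C(C)=CC[C@@H]12 | intermediate
17 | 2-(2,5-dimethoxy-4-{[(1R,4aS,6R,8aR)-2,6,8a-trimethyl-5-methylidene-1,4,4a,5,6,7,8,8a-octahydronaphthalen-1-yl]methyl}phenyl)acetaldehyde | C=C1[C@H](C)CC[C@]2(C)[C@H](Cc3cc(OC)c(CC=O)cc3OC)C(C)=CC[C@@H]12 | intermediate
18 | 2-(2,5-dimethoxy-4-{[(1R,4aS,6R,8aR)-2,6,8a-trimethyl-5-methylidene-1,4,4a,5,6,7,8,8a-octahydronaphthalen-1-yl]methyl}phenyl)acetic acid | C=C1[C@H](C)CC[C@]2(C)[C@H](Cc3cc(OC)c(CC(=O)O)cc3OC)C(C)=CC[C@@H]12 | intermediate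
19 | 2-(3,6-dioxo-4-{[(1R,4aS,6R,8aR)-2,6,8a-trimethyl-5-methylidene-1,4,4a,5,6,7,8,8a-octahydronaphthalen-1-yl]methyl}cyclohexa-1,4-dien-1-yl)acetic acid | C=C1[C@H](C)CC[C@]2(C)[C@H](CC3=CC(=O)C(CC(=O)O)=CC3=O)C(C)=CC[C@@H]12 | intermediate
20 | 2-(2,5-dihydroxy-4-{[(1R,4aS,6R,8aR)-2,6,8a-trimethyl-5-methylidene-1,4,4a,5,6,7,8,8a-octahydronaphthalen-1-yl]methyl}phenyl)acetic acid | C=C1[C@H](C)CC[C@]2(C)[C@H](Cc3cc(O)c(CC(=O)O)cc3O)C(C)=CC[C@@H]12 | target

Total step count: 11. Longest linear sequence: 9 steps (steps 1, 2, 4, 5, 7, 8, 9, 10, 11 from but-2-yn-1-ol).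

Steps most likely to fail

Step 7. What may go wrong: direct alkenyl–aryl coupling or hydrodeiodination before the 6-exo insertion, loss of the C9 hydrogen from the alkylnickel, or poor facial selectivity at C9. The fallback uses known chemistry, sets out from 10 and 12 and comes back at 13. Suzuki–Miyaura vinylation of 12 (potassium vinyltrifluoroborate, PdCl2(dppf), Cs2CO3, THF/H2O, 70 °C) should give 2-(4-ethenyl-2,5-dimethoxyphenyl)ethan-1-ol F1. Olefin cross-metathesis of the vinyl group of 10 with excess F1 (second-generation Grubbs catalyst, CH2Cl2, 40 °C; the alkenyl iodide is inert) should then give the (E)-styrene (2R,3R)-3-{(E)-2-[4-(2-hydroxyethyl)-2,5-dimethoxyphenyl]ethenyl}-2-[(2Z)-3-iodobut-2-en-1-yl]-3-methylcyclohexan-1-one F2. An intramolecular reductive Heck cyclisation of F2 (Pd(OAc)2, PPh3, HCO2Na, Bu4NCl, DMF, 80 °C) closes the same C8–C9 bond 6-exo onto the styrene, formate reduces the benzylic palladium, and the same insertion geometry should give 13.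

Step 4. What may go wrong: slow C-alkylation of the hindered enolate with proton exchange, or attack on the face syn to the silylvinyl group, so that the C5 configuration is eroded. The fallback replaces kinetic by thermodynamic control; it sets out from 9 as obtained (mixed with its C5 epimer) and comes back at 9. Because C5 is α to the ketone, equilibration with NaOMe in MeOH at rt should funnel the mixture toward the isomer in which the side chain and the bulky silylvinyl group are trans and both equatorial, which is 9; no new compound is made.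

Step 11. What may go wrong: oxidative decarboxylation of the arylacetic acid at the arene radical-cation stage, or attack of the carboxyl group or an alkene on the quinone before it is reduced. The fallback is a non-oxidative, nucleophilic O-demethylation; it sets out from 18 and comes back at 20. Excess NaSEt in DMF at 130 °C under argon (SN2 at the two aryl methyl ethers, with the carboxylate as spectator), followed by acidification under argon, should give 20 directly; no new compound is made.

Further compounds
F1 | step 7 | 2-(4-ethenyl-2,5-dimethoxyphenyl)ethan-1-ol | C=Cc1cc(OC)c(CCO)cc1OC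
F2 | step 7 | (2R,3R)-3-{(E)-2-[4-(2-hydroxyethyl)-2,5-dimethoxyphenyl]ethenyl}-2-[(2Z)-3-iodobut-2-en-1-yl]-3-methylcyclohexan-1-one | O=C1CCC[C@](C)(/C=C/c2cc(OC)c(CCO)cc2OC)[C@H]1C/C=C(/C)I
F0 | step 4 | none | none
F0 | step 11 | none | none
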